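**Retrosynthetic overview**
- The target is reached by hydrogenolysis of its 5,4'-di-O-benzyl ether; benzyl masks the two phenols that must end up free.
- Ring C (the pyranone) is the only ring built, and it is built last, by oxidative cyclisation of a 2'-hydroxychalcone. Rings A and B are bought as arenes.
- The chalcone comes from the key intermolecular Claisen–Schmidt aldol condensation of a ring A acetophenone with a ring B benzaldehyde (forms the C3–C2 carbon link of the flavone).
- The ring B aldehyde comes from syringaldehyde by C2 bromination, CuCl-catalysed methoxylation and O-benzylation. The ring A ketone comes from 2',6'-dihydroxy-4'-methoxyacetophenone by mono-O-benzylation.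

Assumption: the target has no stereocentre or other stereogenic element, so it is achiral and no stereocontrol is needed; 2',6'-dihydroxy-4'-methoxyacetophenone is taken as a catalogue starting material.

**Route**

Step 1
Reactants: 1 syringaldehyde (4-hydroxy-3,5-dimethoxybenzaldehyde)
Product: 2 2-bromo-4-hydroxy-3,5-dimethoxybenzaldehyde
Conditions: Br2 (1.05 equiv), NaOAc (1.2 equiv), AcOH, rt, 3 h
Reagents that add atoms: bromine, BrBr
Why: Electrophilic aromatic bromination; C2 (equivalent to C6) is the only free position and is activated ortho/para by the two methoxy groups, so one monobromide forms.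

Step 2
Reactants: 2 2-bromo-4-hydroxy-3,5-dimethoxybenzaldehyde
Product: 3 4-hydroxy-2,3,5-trimethoxybenzaldehyde
Conditions: NaOMe (5 equiv, 25% in MeOH), CuCl (0.3 equiv), DMF, 110 °C, N2, 4 h; then 2 M HCl
Reagents that add atoms: sodium methoxide, C[O-].[Na+]
Why: Ullmann-type CuCl-catalysed methoxylation of an aryl bromide activated by the ortho formyl group (the 5-bromovanillin to syringaldehyde transformation), with the phenoxide shielding the aldehyde from Cannizzaro chemistry.

Step 3
Reactants: 3 4-hydroxy-2,3,5-trimethoxybenzaldehyde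
Product: 4 4-(benzyloxy)-2,3,5-trimethoxybenzaldehyde
Conditions: BnBr (1.2 equiv), K2CO3 (1.5 equiv), DMF, 60 °C, 4 h
Reagents that add atoms: benzyl bromide, BrCc1ccccc1
Why: Williamson ether synthesis on the only phenol, which blocks the acidic 4-OH before the base-mediated condensation.

Step 4
Reactants: 5 2',6'-dihydroxy-4'-methoxyacetophenone (1-(2,6-dihydroxy-4-methoxyphenyl)ethanone)
Product: 6 1-[2-(benzyloxy)-6-hydroxy-4-methoxyphenyl]ethanone
Conditions: BnBr (1.05 equiv), K2CO3 (1.1 equiv), acetone, reflux, 6 h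
Reagents that add atoms: benzyl bromide, BrCc1ccccc1
Why: Williamson mono-etherification of a symmetric bis-phenol; after the first alkylation the remaining OH is chelated to the carbonyl and too unreactive to alkylate again.

Step 5
Reactants: 6 1-[2-(benzyloxy)-6-hydroxy-4-methoxyphenyl]ethanone; 4 4-(benzyloxy)-2,3,5-trimethoxybenzaldehyde
Product: 8 (E)-1-[2-(benzyloxy)-6-hydroxy-4-methoxyphenyl]-3-[4-(benzyloxy)-2,3,5-trimethoxyphenyl]prop-2-en-1-one, via aldol adduct 7 (not isolated)
Conditions: KOH (50% aq, 10 equiv), EtOH, rt, 48 h; then cold 1 M HCl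
Reagents that add atoms: none
Why: Claisen–Schmidt crossed aldol condensation of the methyl ketone enolate with a non-enolisable aldehyde, followed by E1cB dehydration to the conjugated E-enone, which also removes the racemic carbinol centre of 7.

Step 6
Reactants: 8 (E)-1-[2-(benzyloxy)-6-hydroxy-4-methoxyphenyl]-3-[4-(benzyloxy)-2,3,5-trimethoxyphenyl]prop-2-en-1-one
Product: 10 5-(benzyloxy)-2-[4-(benzyloxy)-2,3,5-trimethoxyphenyl]-7-methoxy-4H-chromen-4-one, via flavanone 9 (not isolated)
Conditions: I2 (0.1 equiv), DMSO, 130 °C, 3 h; then aq Na2S2O3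
Reagents that add atoms: none
Why: Intramolecular oxa-Michael closure of the 2'-phenol to the flavanone, then iodine-catalysed dehydrogenation with DMSO as terminal oxidant (the standard chalcone-to-flavone oxidative cyclisation); the transient C2 centre of 9 is lost when ring C becomes unsaturated.

Step 7
Reactants: 10 5-(benzyloxy)-2-[4-(benzyloxy)-2,3,5-trimethoxyphenyl]-7-methoxy-4H-chromen-4-one
Product: 11 5-hydroxy-2-(4-hydroxy-2,3,5-trimethoxyphenyl)-7-methoxy-4H-chromen-4-one (5,4'-dihydroxy-7,2',3',5'-tetramethoxyflavone)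
Conditions: H2 (1 atm), 10% Pd/C, EtOAc/MeOH 1:1, rt, 3 h, stopped at full conversion
Reagents that add atoms: none
Why: Catalytic hydrogenolysis cleaves both benzyl aryl ethers while the methyl ethers and the vinylogous-ester C2=C3 bond of the chromone are inert at 1 atm and room temperature.

**Compound list**
1 | syringaldehyde (4-hydroxy-3,5-dimethoxybenzaldehyde) | COc1cc(C=O)cc(OC)c1O | starting material
2 | 2-bromo-4-hydroxy-3,5-dimethoxybenzaldehyde | COc1cc(C=O)c(Br)c(OC)c1O | intermediate
3 | 4-hydroxy-2,3,5-trimethoxybenzaldehyde | COc1cc(C=O)c(OC)c(OC)c1O | intermediate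
4 | 4-(benzyloxy)-2,3,5-trimethoxybenzaldehyde | COc1cc(C=O)c(OC)c(OC)c1OCc1ccccc1 | intermediate
5 | 2',6'-dihydroxy-4'-methoxyacetophenone | CC(=O)c1c(O)cc(OC)cc1O | starting material
6 | 1-[2-(benzyloxy)-6-hydroxy-4-methoxyphenyl]ethanone | CC(=O)c1c(O)cc(OC)cc1OCc1ccccc1 | intermediate
7 | aldol adduct, racemic 1-[2-(benzyloxy)-6-hydroxy-4-methoxyphenyl]-3-[4-(benzyloxy)-2,3,5-trimethoxyphenyl]-3-hydroxypropan-1-one (not isolated) | COc1cc(O)c(C(=O)CC(O)c2cc(OC)c(OCc3ccccc3)c(OC)c2OC)c(OCc2ccccc2)c1 | intermediate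
8 | (E)-1-[2-(benzyloxy)-6-hydroxy-4-methoxyphenyl]-3-[4-(benzyloxy)-2,3,5-trimethoxyphenyl]prop-2-en-1-one | COc1cc(O)c(C(=O)/C=C/c2cc(OC)c(OCc3ccccc3)c(OC)c2OC)c(OCc2ccccc2)c1 | intermediate
9 | flavanone, racemic 5-(benzyloxy)-2-[4-(benzyloxy)-2,3,5-trimethoxyphenyl]-7-methoxychroman-4-one (not isolated) | COc1cc(OCc2ccccc2)c2c(c1)OC(c1cc(OC)c(OCc3ccccc3)c(OC)c1OC)CC2=O | intermediate
10 | 5-(benzyloxy)-2-[4-(benzyloxy)-2,3,5-trimethoxyphenyl]-7-methoxy-4H-chromen-4-one | COc1cc(OCc2ccccc2)c2c(=O)cc(-c3cc(OC)c(OCc4ccccc4)c(OC)c3OC)oc2c1 | intermediate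
11 | 5-hydroxy-2-(4-hydroxy-2,3,5-trimethoxyphenyl)-7-methoxy-4H-chromen-4-one | COc1cc(O)c2c(=O)cc(-c3cc(OC)c(O)c(OC)c3OC)oc2c1 | target

**Summary**
Total step count: 7. Longest linear sequence: 6 steps (steps 1, 2, 3, 5, 6, 7 from syringaldehyde); step 4 is a one-step side branch.

**Steps most likely to fail, with fallbacks**

Step 2 (methoxylation of a doubly ortho-substituted bromide; risk of slow coupling or hydrodebromination). The fallback replaces the C–O coupling by bromine–lithium exchange, borylation and oxidation. It sets out from compound 2 and comes back at compound 4.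
- Benzylation of 2 (BnBr, K2CO3, DMF) gives 4-(benzyloxy)-2-bromo-3,5-dimethoxybenzaldehyde F1.
- Acetalisation (ethylene glycol, p-TsOH, toluene, Dean–Stark) gives 2-[4-(benzyloxy)-2-bromo-3,5-dimethoxyphenyl]-1,3-dioxolane F2.
- Bromine–lithium exchange (n-BuLi, THF, −78 °C) and trapping with B(OMe)3 gives dimethyl [3-(benzyloxy)-6-(1,3-dioxolan-2-yl)-2,4-dimethoxyphenyl]boronate F3, which is not isolated.
- Oxidation with H2O2/NaOH gives 3-(benzyloxy)-6-(1,3-dioxolan-2-yl)-2,4-dimethoxyphenol F4.
- Methylation (MeI, K2CO3, DMF) gives 2-[4-(benzyloxy)-2,3,5-trimethoxyphenyl]-1,3-dioxolane F5.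
- Hydrolysis with 1 M HCl/THF releases aldehyde 4.

Step 5 (condensation of two hindered, electron-rich partners; risk of incomplete conversion). The fallback is an intermolecular Claisen condensation at the acid oxidation level. It sets out from compound 4, uses compound 6, and comes back at compound 10, bypassing steps 5 and 6.
- Pinnick oxidation of 4 (NaClO2, NaH2PO4, 2-methyl-2-butene, t-BuOH/H2O) gives 4-(benzyloxy)-2,3,5-trimethoxybenzoic acid F6.
- (COCl)2 with catalytic DMF in CH2Cl2 gives 4-(benzyloxy)-2,3,5-trimethoxybenzoyl chloride F7.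
- The dianion of ketone 6 (LiN(SiMe3)2, 3.2 equiv, THF, −78 °C) is C-acylated by F7 to give 1-[2-(benzyloxy)-6-hydroxy-4-methoxyphenyl]-3-[4-(benzyloxy)-2,3,5-trimethoxyphenyl]propane-1,3-dione F8.
- Cyclodehydration (p-TsOH·H2O, toluene, 90 °C) closes ring C to flavone 10.

Step 6 (oxidative cyclisation at 130 °C; risk of partial benzyl loss or stalling at the flavanone). The fallback splits ring closure from dehydrogenation. It sets out from compound 8 and comes back at compound 10.
- Chalcone 8 is cyclised with NaOAc in refluxing EtOH and flavanone 9 is isolated.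
- Flavanone 9 is dehydrogenated with DDQ (1.5 equiv) in refluxing 1,4-dioxane to flavone 10.
- No new compound arises (F0).

**Further compounds**
F1 | step 2 | 4-(benzyloxy)-2-bromo-3,5-dimethoxybenzaldehyde | COc1cc(C=O)c(Br)c(OC)c1OCc1ccccc1
F2 | step 2 | 2-[4-(benzyloxy)-2-bromo-3,5-dimethoxyphenyl]-1,3-dioxolane | COc1cc(C2OCCO2)c(Br)c(OC)c1OCc1ccccc1
F3 | step 2 | dimethyl [3-(benzyloxy)-6-(1,3-dioxolan-2-yl)-2,4-dimethoxyphenyl]boronate | COB(OC)c1c(C2OCCO2)cc(OC)c(OCc2ccccc2)c1OC
F4 | step 2 | 3-(benzyloxy)-6-(1,3-dioxolan-2-yl)-2,4-dimethoxyphenol | COc1cc(C2OCCO2)c(O)c(OC)c1OCc1ccccc1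
F5 | step 2 | 2-[4-(benzyloxy)-2,3,5-trimethoxyphenyl]-1,3-dioxolane | COc1cc(C2OCCO2)c(OC)c(OC)c1OCc1ccccc1
F6 | step 5 | 4-(benzyloxy)-2,3,5-trimethoxybenzoic acid | COc1cc(C(=O)O)c(OC)c(OC)c1OCc1ccccc1
F7 | step 5 | 4-(benzyloxy)-2,3,5-trimethoxybenzoyl chloride | COc1cc(C(=O)Cl)c(OC)c(OC)c1OCc1ccccc1
F8 | step 5 | 1-[2-(benzyloxy)-6-hydroxy-4-methoxyphenyl]-3-[4-(benzyloxy)-2,3,5-trimethoxyphenyl]propane-1,3-dione | COc1cc(O)c(C(=O)CC(=O)c2cc(OC)c(OCc3ccccc3)c(OC)c2OC)c(OCc2ccccc2)c1
F0 | step 6 | none | none
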